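Ring A carries oxygen on C5, C7 and C8a in a 1,3,5 pattern, with prenyl on C8 wedged between O1 and the 7-methoxy group. The route exploits this pattern by building ring A instead of substituting it: a thermal benzannulation joins 3-(benzyloxy)cyclobutenone (supplying C8a, C6, C5, C4a) to a prenyl-substituted methoxyalkyne (C8, C7), forming C8–C8a, C6–C7 and C4a–C8a and giving a phenol with O1, prenyl, methoxy and a benzyl-masked 5-oxygen already in place. Ortho-formylation at C4a, chromone closure, rhodium-catalysed asymmetric arylation at C2, trans-selective enolate hydroxylation at C3 and two mild deprotections then give the (2R,3R)-dihydroflavonol.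

Key step: step 3

Structure check: the target is the 2,3-trans dihydroflavonol with (2R,3R) configuration. Flavanone 19 has the same spatial arrangement at C2 but the descriptor S, because C3 ranks below the aryl group until it carries oxygen.

Assumption: the (S) antipode of the diphosphine in step 7 is taken to give the (2S)-flavanone 19. If a first run shows the opposite sense, the (R) antipode is used and nothing else changes.

Step 1
Reactants: 1 chloroacetaldehyde dimethyl acetal; 2 prenyl bromide
Product: 4 1-methoxy-5-methylhex-4-en-1-yne, via lithium methoxyacetylide 3 (not isolated)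
Conditions: LiNEt2 (3.0 equiv, from Et2NH/n-BuLi), THF, 0 °C; then 2 (1.3 equiv), DMPU, −20 °C to rt; distillation
Reagents that add atoms: none
Why: Three equivalents of LiNEt2 convert the chloroacetal into LiC≡COMe by two eliminations and one deprotonation, and SN2 alkylation of this acetylide at the primary carbon of the allylic bromide gives the skipped enyne, with no base left over to isomerise the doubly activated CH2 group.

Step 2
Reactants: 5 3-ethoxycyclobut-2-en-1-one
Product: 6 3-(benzyloxy)cyclobut-2-en-1-one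
Conditions: BnOH (2 equiv), camphorsulfonic acid (5 mol%), toluene, 40 °C, reduced pressure (EtOH stripped)
Reagents that add atoms: benzyl alcohol, OCc1ccccc1
Why: This is an acid-catalysed transetherification of a vinylogous ester, in which O-protonation allows benzyl alcohol to add at C3 and ethanol to leave (the same addition–elimination by which dilute acid hydrolyses 5 to cyclobutane-1,3-dione), and removal of ethanol drives the exchange.

Step 3
Reactants: 6 3-(benzyloxy)cyclobut-2-en-1-one; 4 1-methoxy-5-methylhex-4-en-1-yne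
Product: 11 5-(benzyloxy)-3-methoxy-2-(3-methylbut-2-enyl)phenol, via benzyloxy vinylketene 7 (not isolated), via 4-vinylcyclobutenone 8 (not isolated), via dienylketene 9 (not isolated), via cyclohexadienone tautomer 10 (not isolated)
Conditions: 4 (1.6 equiv), toluene (0.5 M), sealed tube, 110 °C then 145 °C; then KOH, MeOH, rt
Reagents that add atoms: none
Why: Heating opens 6 by conrotatory 4π electrocyclic cleavage of its C1–C4 bond to vinylketene 7, which the electron-rich ynol ether 4 traps in a [2+2] cycloaddition to give 4-vinylcyclobutenone 8; a second 4π opening gives dienylketene 9. Ring A is then closed by a thermal disrotatory 6π electrocyclisation that forms C4a–C8a, and dienone 10 tautomerises irreversibly to the phenol. The closest known reaction is the Danheiser benzannulation of cyclobutenones with alkoxyalkynes; the one untested variable is the 3-alkoxy group on the cyclobutenone partner, but the same 3-alkoxycyclobutenone unit is present in intermediate 8 of every such reaction and opens under these conditions, hence the second, hotter stage. No stereocentre is created. The step needs only regiocontrol in the [2+2] event, which the polarisation of 4 supplies: its nucleophilic prenyl-bearing carbon attacks the sp carbon of the ketene, so that prenyl lands ortho (C8) and methoxy meta (C7) to the new hydroxyl (O1 on C8a), with benzyloxy on C5. A methyl ynol ether cannot lose an alkene by retro-ene fragmentation, the skipped prenyl alkene has no pericyclic outlet, and the closing KOH/MeOH treatment returns any phenol that a ketene has O-acylated.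

Step 4
Reactants: 11 5-(benzyloxy)-3-methoxy-2-(3-methylbut-2-enyl)phenol
Product: 13 6-(benzyloxy)-2-hydroxy-4-methoxy-3-(3-methylbut-2-enyl)benzaldehyde, via salicyl alcohol 12 (not isolated)
Conditions: MgCl2 (2 equiv), Et3N (4 equiv), (CH2O)n (6 equiv), MeCN, 80 °C; cold dilute HCl work-up
Reagents that add atoms: paraformaldehyde (as formaldehyde), C=O
Why: In this Casnati–Skattebøl ortho-formylation the magnesium phenoxide delivers formaldehyde through a six-membered chelate to the only free ortho carbon (C4a; the other ortho site holds prenyl and C6 lies para, outside the chelate), a second formaldehyde oxidises the salicyl alkoxide by Oppenauer-type hydride transfer, and the basic medium cannot cyclise the ortho-prenylphenol to a chroman.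

Step 5
Reactants: 13 6-(benzyloxy)-2-hydroxy-4-methoxy-3-(3-methylbut-2-enyl)benzaldehyde
Product: 14 3-(benzyloxy)-2-(1-hydroxyprop-2-yn-1-yl)-5-methoxy-6-(3-methylbut-2-enyl)phenol (racemic)
Conditions: HC≡CMgBr (3.5 equiv), THF, 0 °C to rt; sat. NH4Cl, 0 °C; crude used at once
Reagents that add atoms: ethynylmagnesium bromide, C#C[Mg]Br
Why: In this Grignard 1,2-addition the first equivalent forms the magnesium phenoxide, whose chelation to the formyl oxygen activates the electron-rich aldehyde toward the alkynyl nucleophile, and the racemic carbinol centre is erased in step 6.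

Step 6
Reactants: 14 3-(benzyloxy)-2-(1-hydroxyprop-2-yn-1-yl)-5-methoxy-6-(3-methylbut-2-enyl)phenol
Product: 17 5-(benzyloxy)-7-methoxy-8-(3-methylbut-2-enyl)-4H-chromen-4-one, via ynone 15 (not isolated), via diethylamino enone 16 (not isolated)
Conditions: MnO2 (15 equiv), CH2Cl2, rt; filter; Et2NH (1.5 equiv), EtOH, rt; then AcOH, 60 °C
Reagents that add atoms: none
Why: MnO2 oxidises the benzylic and propargylic carbinol selectively, Et2NH adds to the terminal ynone to give the enaminone, and the ortho-hydroxyl then closes ring C by 6-endo addition–elimination at C2 with loss of the amine (the enaminone chromone synthesis), a path that excludes 5-exo closure to a benzofuranone.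

Step 7
Reactants: 17 5-(benzyloxy)-7-methoxy-8-(3-methylbut-2-enyl)-4H-chromen-4-one; 18 [4-(methoxymethoxy)phenyl]boronic acid
Product: 19 (2S)-5-(benzyloxy)-7-methoxy-2-[4-(methoxymethoxy)phenyl]-8-(3-methylbut-2-enyl)-2,3-dihydro-4H-chromen-4-one
Conditions: [Rh(OH)(cod)]2 (1.5 mol%), (S)-MeO-F12-BIPHEP (3.3 mol%), 18 (2.5 equiv), toluene/H2O (20:1), 35 °C
Reagents that add atoms: none
Why: In this Hayashi–Miyaura asymmetric 1,4-addition the aryl–rhodium species, made more reactive toward the electron-rich chromone by the electron-poor diphosphine, inserts the C2=C3 bond on the face chosen by the chiral ligand (catalyst control sets C2 as S), and water then protonates the rhodium enolate under base-free conditions that neither open the pyranone nor touch the prenyl alkene.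

Step 8
Reactants: 19 (2S)-5-(benzyloxy)-7-methoxy-2-[4-(methoxymethoxy)phenyl]-8-(3-methylbut-2-enyl)-2,3-dihydro-4H-chromen-4-one
Product: 21 (2R,3R)-5-(benzyloxy)-3-hydroxy-7-methoxy-2-[4-(methoxymethoxy)phenyl]-8-(3-methylbut-2-enyl)-2,3-dihydro-4H-chromen-4-one, via sodium enolate 20 (not isolated)
Conditions: NaN(SiMe3)2 (1.15 equiv), THF, −78 °C; trans-3-phenyl-2-(phenylsulfonyl)oxaziridine (1.4 equiv), −78 °C; AcOH, −78 °C
Reagents that add atoms: trans-3-phenyl-2-(phenylsulfonyl)oxaziridine, O=S(=O)(N1OC1c1ccccc1)c1ccccc1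
Why: In this Davis enolate hydroxylation the sodium enolate, kept at −78 °C where β-elimination of the C8a aryloxide is slow, is oxidised on the face anti to the C2 aryl group (substrate control by C2), which gives the 2,3-trans, diequatorial (2R,3R) isomer without epoxidising the unactivated prenyl alkene.

Step 9
Reactants: 21 (2R,3R)-5-(benzyloxy)-3-hydroxy-7-methoxy-2-[4-(methoxymethoxy)phenyl]-8-(3-methylbut-2-enyl)-2,3-dihydro-4H-chromen-4-one
Product: 22 (2R,3R)-3,5-dihydroxy-7-methoxy-2-[4-(methoxymethoxy)phenyl]-8-(3-methylbut-2-enyl)-2,3-dihydro-4H-chromen-4-one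
Conditions: MgBr2·OEt2 (4 equiv), toluene/Et2O (4:1), 70 °C; sat. NH4Cl
Reagents that add atoms: none
Why: In this chelation-assisted ether cleavage MgBr2 bridges the C4 carbonyl and the peri 5-oxygen, so that bromide attacks only that benzylic carbon and the 7-methyl ether, the remote MOM ether, the prenyl alkene and both stereocentres are left alone.

Step 10
Reactants: 22 (2R,3R)-3,5-dihydroxy-7-methoxy-2-[4-(methoxymethoxy)phenyl]-8-(3-methylbut-2-enyl)-2,3-dihydro-4H-chromen-4-one
Product: 23 (2R,3R)-3,5-dihydroxy-2-(4-hydroxyphenyl)-7-methoxy-8-(3-methylbut-2-enyl)-2,3-dihydro-4H-chromen-4-one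
Conditions: 3 M aq. HCl/MeOH (1:6), 40 °C
Reagents that add atoms: none
Why: This acid-catalysed acetal solvolysis of the MOM ether in methanol is mild enough for a prenyl group whose neighbours (O1 and 7-OMe) cannot cyclise onto it, and the trans-dihydroflavonol is the stable diastereomer in dilute acid, so C2 and C3 are retained.

Compound list
1 | chloroacetaldehyde dimethyl acetal (2-chloro-1,1-dimethoxyethane) | COC(CCl)OC | starting material
2 | prenyl bromide (1-bromo-3-methylbut-2-ene) | CC(C)=CCBr | starting material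
3 | lithium methoxyacetylide | COC#C[Li] | intermediate (not isolated)
4 | 1-methoxy-5-methylhex-4-en-1-yne | COC#CCC=C(C)C | intermediate
5 | 3-ethoxycyclobut-2-en-1-one | CCOC1=CC(=O)C1 | starting material
6 | 3-(benzyloxy)cyclobut-2-en-1-one | O=C1C=C(OCc2ccccc2)C1 | intermediate
7 | 3-(benzyloxy)buta-1,3-dien-1-one (vinylketene) | O=C=CC(=C)OCc1ccccc1 | intermediate (not isolated)
8 | 4-[1-(benzyloxy)ethenyl]-3-methoxy-2-(3-methylbut-2-enyl)cyclobut-2-en-1-one, racemic at C4 | O=C1C(CC=C(C)C)=C(OC)C1C(=C)OCc1ccccc1 | intermediate (not isolated)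
9 | (3E)-5-(benzyloxy)-3-methoxy-2-(3-methylbut-2-enyl)hexa-1,3,5-trien-1-one (dienylketene) | O=C=C(CC=C(C)C)/C(OC)=C\C(=C)OCc1ccccc1 | intermediate (not isolated)
10 | 5-(benzyloxy)-3-methoxy-2-(3-methylbut-2-enyl)cyclohexa-2,4-dien-1-one | O=C1C(CC=C(C)C)=C(OC)C=C(OCc2ccccc2)C1 | intermediate (not isolated)
11 | 5-(benzyloxy)-3-methoxy-2-(3-methylbut-2-enyl)phenol | COc1cc(OCc2ccccc2)cc(O)c1CC=C(C)C | intermediate
12 | 3-(benzyloxy)-2-(hydroxymethyl)-5-methoxy-6-(3-methylbut-2-enyl)phenol | COc1cc(OCc2ccccc2)c(CO)c(O)c1CC=C(C)C | intermediate (not isolated)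
13 | 6-(benzyloxy)-2-hydroxy-4-methoxy-3-(3-methylbut-2-enyl)benzaldehyde | COc1cc(OCc2ccccc2)c(C=O)c(O)c1CC=C(C)C | intermediate
14 | 3-(benzyloxy)-2-(1-hydroxyprop-2-yn-1-yl)-5-methoxy-6-(3-methylbut-2-enyl)phenol, racemic | COc1cc(OCc2ccccc2)c(C(O)C#C)c(O)c1CC=C(C)C | intermediate
15 | 1-[6-(benzyloxy)-2-hydroxy-4-methoxy-3-(3-methylbut-2-enyl)phenyl]prop-2-yn-1-one | COc1cc(OCc2ccccc2)c(C(=O)C#C)c(O)c1CC=C(C)C | intermediate (not isolated)
16 | (E)-1-[6-(benzyloxy)-2-hydroxy-4-methoxy-3-(3-methylbut-2-enyl)phenyl]-3-(diethylamino)prop-2-en-1-one | CCN(CC)/C=C/C(=O)c1c(O)c(CC=C(C)C)c(OC)cc1OCc1ccccc1 | intermediate (not isolated)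
17 | 5-(benzyloxy)-7-methoxy-8-(3-methylbut-2-enyl)-4H-chromen-4-one | COc1cc(OCc3ccccc3)c2c(c1CC=C(C)C)OC=CC2=O | intermediate
18 | [4-(methoxymethoxy)phenyl]boronic acid | COCOc1ccc(cc1)B(O)O | starting material
19 | (2S)-5-(benzyloxy)-7-methoxy-2-[4-(methoxymethoxy)phenyl]-8-(3-methylbut-2-enyl)-2,3-dihydro-4H-chromen-4-one | COc1cc(OCc3ccccc3)c2c(c1CC=C(C)C)O[C@H](c1ccc(OCOC)cc1)CC2=O | intermediate
20 | sodium (2S)-5-(benzyloxy)-7-methoxy-2-[4-(methoxymethoxy)phenyl]-8-(3-methylbut-2-enyl)-2H-chromen-4-olate | COc1cc(OCc3ccccc3)c2c(c1CC=C(C)C)O[C@H](c1ccc(OCOC)cc1)C=C2[O-].[Na+] | intermediate (not isolated)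
21 | (2R,3R)-5-(benzyloxy)-3-hydroxy-7-methoxy-2-[4-(methoxymethoxy)phenyl]-8-(3-methylbut-2-enyl)-2,3-dihydro-4H-chromen-4-one | COc1cc(OCc3ccccc3)c2c(c1CC=C(C)C)O[C@H](c1ccc(OCOC)cc1)[C@@H](O)C2=O | intermediate
22 | (2R,3R)-3,5-dihydroxy-7-methoxy-2-[4-(methoxymethoxy)phenyl]-8-(3-methylbut-2-enyl)-2,3-dihydro-4H-chromen-4-one | COc1cc(O)c2c(c1CC=C(C)C)O[C@H](c1ccc(OCOC)cc1)[C@@H](O)C2=O | intermediate
23 | (2R,3R)-3,5-dihydroxy-2-(4-hydroxyphenyl)-7-methoxy-8-(3-methylbut-2-enyl)-2,3-dihydro-4H-chromen-4-one | COc1cc(O)c2c(c1CC=C(C)C)O[C@H](c1ccc(O)cc1)[C@@H](O)C2=O | target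

Total step count: 10.
Longest linear sequence: 9 steps (steps 2 to 10 from 5; equally steps 1 and 3 to 10 from 1).

Steps most likely to fail

Step 3 (ring A benzannulation). Donation from the 3-benzyloxy group may slow the first 4π ring opening until oligomerisation of the ketene or of the ynol ether competes, or the sequence may stall at the vinylcyclobutenone stage. The fallback uses classical acylphloroglucinol chemistry, with ring A bought instead of built. It sets out from prenyl bromide 2 and commercial 1-(2,6-dihydroxy-4-methoxyphenyl)ethan-1-one (COc1cc(O)c(C(C)=O)c(O)c1), whose two free ring positions are equivalent. C-Prenylation with 2 in aqueous KOH at 0 °C should give 1-[2,6-dihydroxy-4-methoxy-3-(3-methylbut-2-enyl)phenyl]ethan-1-one F1. One equivalent of BnBr with K2CO3 in acetone should benzylate the hydroxyl remote from the prenyl group (the other is flanked on both sides) to give 1-[6-(benzyloxy)-2-hydroxy-4-methoxy-3-(3-methylbut-2-enyl)phenyl]ethan-1-one F2. DMF dimethyl acetal in toluene at 90 °C should give (E)-1-[6-(benzyloxy)-2-hydroxy-4-methoxy-3-(3-methylbut-2-enyl)phenyl]-3-(dimethylamino)prop-2-en-1-one F3, which should close in AcOH at 60 °C to chromone 17, where the route is rejoined before step 7.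

Step 8 (C3 hydroxylation). β-Elimination of the C8a aryloxide from the enolate with reversible ring opening would erode the configuration at C2; leakage to the cis isomer or further oxidation of the product alkoxide are also possible. The fallback is the chalcone epoxide route, in which the C3 oxygen is installed before ring C is closed. It sets out from chromone 17. Hot aqueous NaOH in EtOH should cleave the pyranone with loss of formate to the acetophenone F2 (the same compound as in the fallback to step 3). MOMCl/iPr2NEt should give 1-[6-(benzyloxy)-4-methoxy-2-(methoxymethoxy)-3-(3-methylbut-2-enyl)phenyl]ethan-1-one F4. Claisen–Schmidt condensation with commercial 4-(methoxymethoxy)benzaldehyde (COCOc1ccc(C=O)cc1; KOH, EtOH) should give (E)-1-[6-(benzyloxy)-4-methoxy-2-(methoxymethoxy)-3-(3-methylbut-2-enyl)phenyl]-3-[4-(methoxymethoxy)phenyl]prop-2-en-1-one F5. Juliá–Colonna epoxidation (poly-L-leucine, urea–H2O2, DBU, THF), a nucleophilic oxidation that ignores the prenyl alkene, should give [(2R,3S)-3-[4-(methoxymethoxy)phenyl]oxiran-2-yl][6-(benzyloxy)-4-methoxy-2-(methoxymethoxy)-3-(3-methylbut-2-enyl)phenyl]methanone F6. HCl in MeOH at 45 °C should remove both MOM groups and let the freed hydroxyl open the epoxide at the benzylic carbon with inversion, giving (2R,3R)-5-(benzyloxy)-3-hydroxy-2-(4-hydroxyphenyl)-7-methoxy-8-(3-methylbut-2-enyl)-2,3-dihydro-4H-chromen-4-one F7. Debenzylation of F7 under the conditions of step 9 should then give target 23 directly.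

Step 6 (oxidation and chromone closure, including the handling of carbinol 14). The electron-rich ortho-hydroxybenzylic carbinol may lose water to an ortho-quinone methide before it is oxidised, MnO2 may oxidise the free phenol, or the terminal ynone may oligomerise. In the fallback the phenol is masked before the C–C bond is made and the oxidant is a hypervalent iodine reagent. It sets out from aldehyde 13. MOMCl/iPr2NEt should give 6-(benzyloxy)-4-methoxy-2-(methoxymethoxy)-3-(3-methylbut-2-enyl)benzaldehyde F8. HC≡CMgBr should give 1-[6-(benzyloxy)-4-methoxy-2-(methoxymethoxy)-3-(3-methylbut-2-enyl)phenyl]prop-2-yn-1-ol F9, which can no longer form a quinone methide. Dess–Martin periodinane with NaHCO3 should give 1-[6-(benzyloxy)-4-methoxy-2-(methoxymethoxy)-3-(3-methylbut-2-enyl)phenyl]prop-2-yn-1-one F10. Et2NH should give (E)-1-[6-(benzyloxy)-4-methoxy-2-(methoxymethoxy)-3-(3-methylbut-2-enyl)phenyl]-3-(diethylamino)prop-2-en-1-one F11, and HCl in MeOH at rt should then unmask the phenol, which closes onto the enaminone to give chromone 17, where the route is rejoined.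

Further compounds
F1 | step 3 | 1-[2,6-dihydroxy-4-methoxy-3-(3-methylbut-2-enyl)phenyl]ethan-1-one | COc1cc(O)c(C(C)=O)c(O)c1CC=C(C)C
F2 | step 3 | 1-[6-(benzyloxy)-2-hydroxy-4-methoxy-3-(3-methylbut-2-enyl)phenyl]ethan-1-one | COc1cc(OCc2ccccc2)c(C(C)=O)c(O)c1CC=C(C)C
F3 | step 3 | (E)-1-[6-(benzyloxy)-2-hydroxy-4-methoxy-3-(3-methylbut-2-enyl)phenyl]-3-(dimethylamino)prop-2-en-1-one | CN(C)/C=C/C(=O)c1c(O)c(CC=C(C)C)c(OC)cc1OCc1ccccc1
F4 | step 8 | 1-[6-(benzyloxy)-4-methoxy-2-(methoxymethoxy)-3-(3-methylbut-2-enyl)phenyl]ethan-1-one | COCOc1c(CC=C(C)C)c(OC)cc(OCc2ccccc2)c1C(C)=O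
F5 | step 8 | (E)-1-[6-(benzyloxy)-4-methoxy-2-(methoxymethoxy)-3-(3-methylbut-2-enyl)phenyl]-3-[4-(methoxymethoxy)phenyl]prop-2-en-1-one | COCOc1c(CC=C(C)C)c(OC)cc(OCc2ccccc2)c1C(=O)/C=C/c1ccc(OCOC)cc1
F6 | step 8 | [(2R,3S)-3-[4-(methoxymethoxy)phenyl]oxiran-2-yl][6-(benzyloxy)-4-methoxy-2-(methoxymethoxy)-3-(3-methylbut-2-enyl)phenyl]methanone | COCOc1c(CC=C(C)C)c(OC)cc(OCc2ccccc2)c1C(=O)[C@@H]1O[C@H]1c1ccc(OCOC)cc1
F7 | step 8 | (2R,3R)-5-(benzyloxy)-3-hydroxy-2-(4-hydroxyphenyl)-7-methoxy-8-(3-methylbut-2-enyl)-2,3-dihydro-4H-chromen-4-one | COc1cc(OCc3ccccc3)c2c(c1CC=C(C)C)O[C@H](c1ccc(O)cc1)[C@@H](O)C2=O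
F8 | step 6 | 6-(benzyloxy)-4-methoxy-2-(methoxymethoxy)-3-(3-methylbut-2-enyl)benzaldehyde | COCOc1c(CC=C(C)C)c(OC)cc(OCc2ccccc2)c1C=O
F9 | step 6 | 1-[6-(benzyloxy)-4-methoxy-2-(methoxymethoxy)-3-(3-methylbut-2-enyl)phenyl]prop-2-yn-1-ol, racemic | COCOc1c(CC=C(C)C)c(OC)cc(OCc2ccccc2)c1C(O)C#C
F10 | step 6 | 1-[6-(benzyloxy)-4-methoxy-2-(methoxymethoxy)-3-(3-methylbut-2-enyl)phenyl]prop-2-yn-1-one | COCOc1c(CC=C(C)C)c(OC)cc(OCc2ccccc2)c1C(=O)C#C
F11 | step 6 | (E)-1-[6-(benzyloxy)-4-methoxy-2-(methoxymethoxy)-3-(3-methylbut-2-enyl)phenyl]-3-(diethylamino)prop-2-en-1-one | CCN(CC)/C=C/C(=O)c1c(OCOC)c(CC=C(C)C)c(OC)cc1OCc1ccccc1
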